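## Retrosynthetic overview

1. The succinimide ring is closed last: the C15 carboxamide nitrogen attacks the C16 acyl-oxazolidinone carbonyl and the auxiliary leaves.
2. The C12–C13 bond comes from an Evans syn-aldol between aldehyde 11 (C1–C12, C17, with 7β-OAc and 2α-Cl in place) and the boron enolate of succinamoyl oxazolidinone 17; this sets 12S and 13R.
3. Aldehyde 11 comes from a C12 silyl ether; the 7β-oxygen is set by SeO2 allylic oxidation, oxidation to the enone and Luche reduction; the C8=C17 alkene comes from dehydration of the C8 tertiary alcohol.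
4. Rings A and B with C5, C9 and C10 are bought as (+)-sclareolide; the C2 chloride is put in by site-selective radical C–H chlorination and the lactone is reduced to the 8,12-diol.
5. Ring order: rings A and B are present from the start; the imide ring is the only ring formed (step 14).

Convention: labdane numbering is used (C1–C10 decalin, C17 on C8, side chain C11–C12 on C9, imide carbons C13–C16); β is the face of the C10 methyl, α the opposite face; every decalin compound keeps 5α-H, 9α-H and 10β-CH3 of sclareolide.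
Assumption: the N-chloroamide of step 1 is treated as a purchasable reagent (otherwise two steps from 3,5-bis(trifluoromethyl)benzoyl chloride, tert-butylamine and tBuOCl).

## Route

Step 1
Reactants: 1 (+)-sclareolide
Product: 2 2α-chlorosclareolide
Conditions: N-tert-butyl-N-chloro-3,5-bis(trifluoromethyl)benzamide (1.2 equiv), Cs2CO3, PhH, visible light, 55 °C
Reagents that add atoms: N-tert-butyl-N-chloro-3,5-bis(trifluoromethyl)benzamide, CC(C)(C)N(Cl)C(=O)c1cc(cc(c1)C(F)(F)F)C(F)(F)F
Why: Radical chain C–H chlorination by a bulky amidyl radical abstracts the most accessible, most electron-rich methylene hydrogen (C2; C1 and C3 are shielded by the quaternary carbons and ring B is deactivated by the lactone), and chlorine is delivered from the α face away from the axial C10 and C4 methyls, giving the equatorial 2S chloride.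

Step 2
Reactants: 2 2α-chlorosclareolide
Product: 3 2α-chloro-13,14,15,16-tetranorlabdane-8α,12-diol
Conditions: LiAlH4, THF, 0 °C; then H2O, 15% aq NaOH
Reagents that add atoms: none
Why: Hydride reduction of the lactone gives the diol without touching C8 (configuration kept), and the hindered secondary chloride is inert to LiAlH4 at 0 °C.

Step 3
Reactants: 3 2α-chloro-13,14,15,16-tetranorlabdane-8α,12-diol
Product: 4 12-(tert-butyldimethylsilyloxy)-2α-chloro-13,14,15,16-tetranorlabdan-8α-ol
Conditions: TBSCl, imidazole, DMF, 0 °C to rt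
Reagents that add atoms: tert-butyldimethylsilyl chloride, CC(C)(C)[Si](C)(C)Cl
Why: Silyl ether formation is selective for the primary alcohol because the tertiary C8 hydroxyl is far too hindered for TBSCl.

Step 4
Reactants: 4 12-(tert-butyldimethylsilyloxy)-2α-chloro-13,14,15,16-tetranorlabdan-8α-ol
Product: 5 12-(tert-butyldimethylsilyloxy)-2α-chloro-13,14,15,16-tetranorlabd-8(17)-ene
Conditions: SOCl2, pyridine, CH2Cl2, −78 °C
Reagents that add atoms: none
Why: Dehydration through the chlorosulfite (E2 elimination) goes mainly to the exocyclic alkene because the equatorial C8–O bond has no anti-periplanar ring hydrogen, so pyridine removes a C17 methyl proton; minor ring-alkene isomers are removed on AgNO3-impregnated silica.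

Step 5
Reactants: 5 12-(tert-butyldimethylsilyloxy)-2α-chloro-13,14,15,16-tetranorlabd-8(17)-ene
Product: 6 12-(tert-butyldimethylsilyloxy)-2α-chloro-13,14,15,16-tetranorlabd-8(17)-en-7α-ol
Conditions: SeO2 (0.5 equiv), tBuOOH, CH2Cl2, rt
Reagents that add atoms: selenium dioxide, O=[Se]=O (oxygen carrier); tert-butyl hydroperoxide, CC(C)(C)OO (terminal oxygen source)
Why: Riley allylic oxidation (ene reaction, then [2,3]-sigmatropic shift) attacks the ring CH2 at C7 in preference to the C9 methine and delivers oxygen axially to give the 7α alcohol; any enone 7 formed by over-oxidation is carried into the next two steps, which fix C7 anyway.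

Step 6
Reactants: 6 12-(tert-butyldimethylsilyloxy)-2α-chloro-13,14,15,16-tetranorlabd-8(17)-en-7α-ol
Product: 7 12-(tert-butyldimethylsilyloxy)-2α-chloro-13,14,15,16-tetranorlabd-8(17)-en-7-one
Conditions: Dess–Martin periodinane, NaHCO3, CH2Cl2, 0 °C to rt
Reagents that add atoms: none
Why: Buffered Dess–Martin oxidation of the allylic alcohol gives the exocyclic enone without acid or base that could move the alkene into the ring, and it erases the wrong C7 configuration.

Step 7
Reactants: 7 12-(tert-butyldimethylsilyloxy)-2α-chloro-13,14,15,16-tetranorlabd-8(17)-en-7-one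
Product: 8 12-(tert-butyldimethylsilyloxy)-2α-chloro-13,14,15,16-tetranorlabd-8(17)-en-7β-ol
Conditions: NaBH4, CeCl3·7H2O, MeOH, −78 to 0 °C
Reagents that add atoms: none
Why: Luche 1,2-reduction, in which the small hydride adds axially from the α face of the ring B ketone (only axial hydrogens at C5 and C9 on that face), gives the equatorial 7β (7S) alcohol while CeCl3 suppresses conjugate reduction.

Step 8
Reactants: 8 12-(tert-butyldimethylsilyloxy)-2α-chloro-13,14,15,16-tetranorlabd-8(17)-en-7β-ol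
Product: 9 7β-acetoxy-12-(tert-butyldimethylsilyloxy)-2α-chloro-13,14,15,16-tetranorlabd-8(17)-ene
Conditions: Ac2O, pyridine, 4-(dimethylamino)pyridine (cat.), CH2Cl2, rt
Reagents that add atoms: acetic anhydride, CC(=O)OC(C)=O
Why: Nucleophile-catalysed acylation of the unhindered equatorial secondary alcohol proceeds with retention at C7.

Step 9
Reactants: 9 7β-acetoxy-12-(tert-butyldimethylsilyloxy)-2α-chloro-13,14,15,16-tetranorlabd-8(17)-ene
Product: 10 7β-acetoxy-2α-chloro-13,14,15,16-tetranorlabd-8(17)-en-12-ol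
Conditions: HF·pyridine, pyridine, THF, 0 °C to rt
Reagents that add atoms: none
Why: Fluoride-driven desilylation under pyridine-buffered conditions frees the primary alcohol and leaves the allylic acetate, the alkene and the chloride untouched.

Step 10
Reactants: 10 7β-acetoxy-2α-chloro-13,14,15,16-tetranorlabd-8(17)-en-12-ol
Product: 11 7β-acetoxy-2α-chloro-13,14,15,16-tetranorlabd-8(17)-en-12-al
Conditions: Dess–Martin periodinane, NaHCO3, CH2Cl2, 0 °C to rt
Reagents that add atoms: none
Why: Dess–Martin oxidation stops cleanly at the aldehyde under neutral conditions that avoid acid-promoted ene cyclization onto the C8=C17 alkene; the aldehyde is used at once.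

Step 11
Reactants: 12 (R)-4-benzyl-1,3-oxazolidin-2-one; 13 succinic anhydride
Product: 15 4-[(4R)-4-benzyl-2-oxo-1,3-oxazolidin-3-yl]-4-oxobutanoic acid, via N-lithio-(R)-4-benzyl-1,3-oxazolidin-2-one 14 (not isolated)
Conditions: nBuLi, THF, −78 °C; then 13, −78 to 0 °C; aq HCl
Reagents that add atoms: none
Why: N-acylation of the lithiated oxazolidinone by ring-opening of the cyclic anhydride gives the mono-acylated acid directly and leaves the C4 stereocentre untouched.

Step 12
Reactants: 15 4-[(4R)-4-benzyl-2-oxo-1,3-oxazolidin-3-yl]-4-oxobutanoic acid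
Product: 17 4-[(4R)-4-benzyl-2-oxo-1,3-oxazolidin-3-yl]-4-oxobutanamide, via isobutoxycarbonyl mixed anhydride 16 (not isolated)
Conditions: iBuOCOCl, N-methylmorpholine, THF, −15 °C; then NH3 (0.5 M in dioxane, 1.1 equiv), −15 to 0 °C
Reagents that add atoms: ammonia, N
Why: Mixed carbonic anhydride amidation works because ammonia attacks the activated acyl carbon at low temperature much faster than it attacks the N-acyloxazolidinone.

Step 13
Reactants: 11 7β-acetoxy-2α-chloro-13,14,15,16-tetranorlabd-8(17)-en-12-al; 17 4-[(4R)-4-benzyl-2-oxo-1,3-oxazolidin-3-yl]-4-oxobutanamide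
Product: 20 Evans syn-aldol adduct (12S,13R), via bis(dibutylboryl) Z-enolate 18 (not isolated), via dibutylboron aldolate 19 (not isolated)
Conditions: 17 (1.5 equiv), Bu2BOTf (2.2 equiv per 17), Et3N, CH2Cl2, −78 to 0 °C; then 11, −78 to 0 °C; then pH 7 buffer, MeOH, H2O2, 0 °C
Reagents that add atoms: none
Why: In this Evans syn-aldol the Z boron enolate reacts through a closed Zimmerman–Traxler chair whose face is fixed by the (R)-benzyl group, so the C12–C13 bond forms with 12S,13R (syn) configuration regardless of the remote C9 centre; one equivalent of Bu2BOTf masks the carboxamide N–H so that no free Lewis acid is left to open the transition state.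

Step 14
Reactants: 20 Evans syn-aldol adduct (12S,13R)
Product: 21 haterumaimide N
Conditions: 1,8-diazabicyclo[5.4.0]undec-7-ene (DBU, 1.5 equiv), THF, 0 °C to rt; aq NH4Cl
Reagents that add atoms: none
Why: Intramolecular N-acylation (5-exo-trig imide formation) occurs when the carboxamide nitrogen attacks the activated exocyclic imide carbonyl and expels the oxazolidinone; the resulting imide anion shields C13 from epimerization and no nucleophile is present to cleave the acetate.

## Compound list

1 | (+)-sclareolide, (3aR,5aS,9aS,9bR)-3a,6,6,9a-tetramethyldecahydronaphtho[2,1-b]furan-2(1H)-one | C[C@@]12CC[C@H]3C(C)(C)CCC[C@]3(C)[C@H]1CC(=O)O2 | starting material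
2 | 2α-chlorosclareolide (equatorial 2S chloride on ring A) | C[C@@]12CC[C@H]3C(C)(C)C[C@H](Cl)C[C@]3(C)[C@H]1CC(=O)O2 | intermediate
3 | 2α-chloro-13,14,15,16-tetranorlabdane-8α,12-diol (tertiary 8α-OH, 8β-CH3, primary 12-OH) | C[C@@]1(O)CC[C@H]2C(C)(C)C[C@H](Cl)C[C@]2(C)[C@H]1CCO | intermediate
4 | 12-(tert-butyldimethylsilyloxy)-2α-chloro-13,14,15,16-tetranorlabdan-8α-ol | C[C@@]1(O)CC[C@H]2C(C)(C)C[C@H](Cl)C[C@]2(C)[C@H]1CCO[Si](C)(C)C(C)(C)C | intermediate
5 | 12-(tert-butyldimethylsilyloxy)-2α-chloro-13,14,15,16-tetranorlabd-8(17)-ene | C=C1CC[C@H]2C(C)(C)C[C@H](Cl)C[C@]2(C)[C@H]1CCO[Si](C)(C)C(C)(C)C | intermediate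
6 | 12-(tert-butyldimethylsilyloxy)-2α-chloro-13,14,15,16-tetranorlabd-8(17)-en-7α-ol (axial OH, 7R) | C=C1[C@H](O)C[C@H]2C(C)(C)C[C@H](Cl)C[C@]2(C)[C@H]1CCO[Si](C)(C)C(C)(C)C | intermediate
7 | 12-(tert-butyldimethylsilyloxy)-2α-chloro-13,14,15,16-tetranorlabd-8(17)-en-7-one | C=C1C(=O)C[C@H]2C(C)(C)C[C@H](Cl)C[C@]2(C)[C@H]1CCO[Si](C)(C)C(C)(C)C | intermediate
8 | 12-(tert-butyldimethylsilyloxy)-2α-chloro-13,14,15,16-tetranorlabd-8(17)-en-7β-ol (equatorial OH, 7S) | C=C1[C@@H](O)C[C@H]2C(C)(C)C[C@H](Cl)C[C@]2(C)[C@H]1CCO[Si](C)(C)C(C)(C)C | intermediate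
9 | 7β-acetoxy-12-(tert-butyldimethylsilyloxy)-2α-chloro-13,14,15,16-tetranorlabd-8(17)-ene | C=C1[C@@H](OC(C)=O)C[C@H]2C(C)(C)C[C@H](Cl)C[C@]2(C)[C@H]1CCO[Si](C)(C)C(C)(C)C | intermediate
10 | 7β-acetoxy-2α-chloro-13,14,15,16-tetranorlabd-8(17)-en-12-ol | C=C1[C@@H](OC(C)=O)C[C@H]2C(C)(C)C[C@H](Cl)C[C@]2(C)[C@H]1CCO | intermediate
11 | 7β-acetoxy-2α-chloro-13,14,15,16-tetranorlabd-8(17)-en-12-al | C=C1[C@@H](OC(C)=O)C[C@H]2C(C)(C)C[C@H](Cl)C[C@]2(C)[C@H]1CC=O | intermediate
12 | (R)-4-benzyl-1,3-oxazolidin-2-one | O=C1N[C@H](Cc2ccccc2)CO1 | starting material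
13 | succinic anhydride | O=C1CCC(=O)O1 | starting material
14 | N-lithio-(R)-4-benzyl-1,3-oxazolidin-2-one | [Li]N1[C@H](Cc2ccccc2)COC1=O | intermediate
15 | 4-[(4R)-4-benzyl-2-oxo-1,3-oxazolidin-3-yl]-4-oxobutanoic acid | OC(=O)CCC(=O)N1[C@H](Cc2ccccc2)COC1=O | intermediate
16 | isobutoxycarbonyl mixed anhydride of acid 15 | CC(C)COC(=O)OC(=O)CCC(=O)N1[C@H](Cc2ccccc2)COC1=O | intermediate
17 | 4-[(4R)-4-benzyl-2-oxo-1,3-oxazolidin-3-yl]-4-oxobutanamide | NC(=O)CCC(=O)N1[C@H](Cc2ccccc2)COC1=O | intermediate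
18 | bis(dibutylboryl) Z-enolate of 17 (O-boron Z-enolate of the imide; carboxamide nitrogen carries the second Bu2B group) | CCCCB(CCCC)NC(=O)C/C=C(\OB(CCCC)CCCC)N1[C@H](Cc2ccccc2)COC1=O | intermediate
19 | dibutylboron aldolate of 20 (12-O-BBu2, carboxamide N-BBu2) | C=C1[C@@H](OC(C)=O)C[C@H]2C(C)(C)C[C@H](Cl)C[C@]2(C)[C@H]1C[C@H](OB(CCCC)CCCC)[C@@H](CC(=O)NB(CCCC)CCCC)C(=O)N1[C@H](Cc2ccccc2)COC1=O | intermediate
20 | Evans syn-aldol adduct: (4R)-4-benzyl-3-acyl-1,3-oxazolidin-2-one whose acyl group is the (2R,3S)-2-(2-amino-2-oxoethyl)-3-hydroxybutanoyl chain (C16, C13, C12, C11) ending on C9 of the 7β-acetoxy-2α-chloro-8(17)-ene decalin; 12S,13R | C=C1[C@@H](OC(C)=O)C[C@H]2C(C)(C)C[C@H](Cl)C[C@]2(C)[C@H]1C[C@H](O)[C@@H](CC(N)=O)C(=O)N1[C@H](Cc2ccccc2)COC1=O | intermediate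
21 | haterumaimide N, (3R)-3-[(1S)-2-[(1R,3S,4aS,7S,8aS)-3-acetoxy-7-chloro-5,5,8a-trimethyl-2-methylidenedecahydronaphthalen-1-yl]-1-hydroxyethyl]pyrrolidine-2,5-dione | C=C1[C@@H](OC(C)=O)C[C@H]2C(C)(C)C[C@H](Cl)C[C@]2(C)[C@H]1C[C@H](O)[C@H]1CC(=O)NC1=O | target

## Step count and risk

Total step count: 14.
Longest linear sequence: 12 steps (steps 1–10, then 13 and 14, from sclareolide); the donor branch is 2 steps (11 and 12).

Three steps most likely to fail:

Step 13 (aldol with a donor that carries a free primary carboxamide: incomplete enolization, or erosion of selectivity if the Bu2BOTf stoichiometry is off). The fallback sets out from 11 and comes back at 21. (R)-4-Benzyl-1,3-thiazolidine-2-thione is acylated with methyl 4-chloro-4-oxobutanoate (Et3N, CH2Cl2) to give methyl 4-[(4R)-4-benzyl-2-thioxo-1,3-thiazolidin-3-yl]-4-oxobutanoate F5, a donor with no N–H. Its chlorotitanium enolate (TiCl4, iPr2NEt, N-methylpyrrolidinone, CH2Cl2, −78 °C, Crimmins conditions for the Evans-syn sense) adds to 11 to give the 12S,13R thiazolidinethione adduct F6. NH3 (0.5 M in dioxane, 0 °C) displaces the thione auxiliary within minutes, far faster than it attacks the acetate, to give the 12-hydroxy primary amide methyl ester F7. DBU in THF then closes the imide onto the C15 ester with loss of methanol and gives 21.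

Step 14 (imide closure: the C12 alkoxide could instead attack the carbamate carbonyl of the auxiliary, or retro-aldol cleavage could compete). The fallback sets out from 20 and comes back at 21. TESOTf and 2,6-lutidine (CH2Cl2, −78 °C, mild aqueous work-up to hydrolyse any N-silyl amide) give the 12-O-triethylsilyl ether of the adduct F8, in which neither side reaction is possible. NaN(SiMe3)2 (THF, −78 to 0 °C) closes the ring to 12-O-triethylsilyl haterumaimide N F9 with loss of the oxazolidinone. HF·pyridine (THF, 0 °C) removes the silyl group and gives 21.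

Step 4 (dehydration: ring-alkene regioisomers, or participation of the C12 oxygen giving a tetrahydrofuran). The fallback sets out from 2 and comes back at 5, and moves the elimination to an amide substrate, for which I recall high exocyclic selectivity in the sclareolide series. Lactone 2 is opened with MeNH(OMe)·HCl and AlMe3 (CH2Cl2, 0 °C to rt) to the 8α-hydroxy N-methoxy-N-methylamide F1. SOCl2 and pyridine at −78 °C give the 8(17)-ene N-methoxy-N-methylamide F2. iBu2AlH (THF, −78 °C) gives the 8(17)-en-12-al F3, and NaBH4 (MeOH, 0 °C) gives the 8(17)-en-12-ol F4. TBSCl and imidazole then silylate F4 to give 5.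

## Further compounds

F1 | step 4 | 2α-chloro-8α-hydroxy-N-methoxy-N-methyl-13,14,15,16-tetranorlabdan-12-amide | C[C@@]1(O)CC[C@H]2C(C)(C)C[C@H](Cl)C[C@]2(C)[C@H]1CC(=O)N(C)OC
F2 | step 4 | 2α-chloro-N-methoxy-N-methyl-13,14,15,16-tetranorlabd-8(17)-en-12-amide | C=C1CC[C@H]2C(C)(C)C[C@H](Cl)C[C@]2(C)[C@H]1CC(=O)N(C)OC
F3 | step 4 | 2α-chloro-13,14,15,16-tetranorlabd-8(17)-en-12-al | C=C1CC[C@H]2C(C)(C)C[C@H](Cl)C[C@]2(C)[C@H]1CC=O
F4 | step 4 | 2α-chloro-13,14,15,16-tetranorlabd-8(17)-en-12-ol | C=C1CC[C@H]2C(C)(C)C[C@H](Cl)C[C@]2(C)[C@H]1CCO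
F5 | step 13 | methyl 4-[(4R)-4-benzyl-2-thioxo-1,3-thiazolidin-3-yl]-4-oxobutanoate | COC(=O)CCC(=O)N1[C@H](Cc2ccccc2)CSC1=S
F6 | step 13 | syn-aldol adduct of F5 and 11 (12S,13R; thiazolidinethione on the C16 carbonyl, methyl ester at C15) | C=C1[C@@H](OC(C)=O)C[C@H]2C(C)(C)C[C@H](Cl)C[C@]2(C)[C@H]1C[C@H](O)[C@@H](CC(=O)OC)C(=O)N1[C@H](Cc2ccccc2)CSC1=S
F7 | step 13 | 12S-hydroxy-13R primary amide methyl ester (C16 carboxamide, C15 methyl ester) of the 7β-acetoxy-2α-chloro-8(17)-ene decalin | C=C1[C@@H](OC(C)=O)C[C@H]2C(C)(C)C[C@H](Cl)C[C@]2(C)[C@H]1C[C@H](O)[C@@H](CC(=O)OC)C(N)=O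
F8 | step 14 | 12-O-triethylsilyl ether of aldol adduct 20 | C=C1[C@@H](OC(C)=O)C[C@H]2C(C)(C)C[C@H](Cl)C[C@]2(C)[C@H]1C[C@H](O[Si](CC)(CC)CC)[C@@H](CC(N)=O)C(=O)N1[C@H](Cc2ccccc2)COC1=O
F9 | step 14 | 12-O-triethylsilyl haterumaimide N | C=C1[C@@H](OC(C)=O)C[C@H]2C(C)(C)C[C@H](Cl)C[C@]2(C)[C@H]1C[C@H](O[Si](CC)(CC)CC)[C@H]1CC(=O)NC1=O
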